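## Retrosynthetic overview

Numbering is that of spiro[4.5]decane. Ring B is C1–C4 plus the spiro atom C5. Ring A is C5–C10.

1. 19 ⇒ 16: the C9 acetate comes from an α'-acetoxylation. The C1 ester comes from acylation of the alcohol obtained by substrate-controlled reduction of the C1 ketone of dione 16.
2. 16 ⇒ 12: a ligand-controlled copper hydride reduction of one of the two identical enone arms of dienone 12 sets C10 and turns C5 into a stereocentre.
3. 12 ⇒ 10: the key disconnection is C4–C5. Ring A is bought as an arene, and ring B is closed last by alkylative dearomatisation of a phenoxide.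
4. Enabling feature: the spiro atom C5 lies para to the C8 carbonyl carbon and between the methyl-bearing C6 and C10. Ring A is therefore a locally mirror-symmetric 3,5-dimethylphenol in disguise, and its para carbon is the nucleophile.
5. 10 ⇒ aryl bromide 5 plus lactone 3. Lactone 3 carries C1–C4 and the isopropenyl group, with C3 set by a rhodium-catalysed conjugate addition to 1.

Key step: step 7

Assumption: the absolute sense of induction of (S)-BINAP in step 1 and of (S)-DTBM-SEGPHOS in step 8 is assigned by analogy with simple cyclic enones; the ligand antipode would be used if the opposite sense were found.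

## Route

Step 1
Reactants: 1 furan-2(5H)-one; 2 2-isopropenyl-4,4,5,5-tetramethyl-1,3,2-dioxaborolane
Product: 3 (S)-4-(prop-1-en-2-yl)dihydrofuran-2(3H)-one
Conditions: [Rh(OH)(cod)]2 (2.5 mol %), (S)-BINAP (5.5 mol %), dioxane/H2O 10:1, 60 °C
Reagents that add atoms: none
Why: Hayashi–Miyaura rhodium-catalysed 1,4-addition of an alkenylboron reagent to a butenolide, in which the BINAP-bound alkenylrhodium species should add to one enantiotopic face of the flat lactone and so set the later C3.

Step 2
Reactants: 3 (S)-4-(prop-1-en-2-yl)dihydrofuran-2(3H)-one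
Product: 4 (4S)-4-(prop-1-en-2-yl)tetrahydrofuran-2-ol (lactol, both anomers)
Conditions: i-Bu2AlH (1.05 equiv), CH2Cl2, −78 °C; aqueous Rochelle salt
Reagents that add atoms: none
Why: Partial reduction of a γ-lactone, which should stop at the aluminium hemiacetal at low temperature and leaves the stereocentre untouched.

Step 3
Reactants: 5 4-bromo-3,5-dimethylphenol
Product: 6 (4-bromo-3,5-dimethylphenoxy)(tert-butyl)dimethylsilane
Conditions: TBSCl, imidazole, DMF, rt
Reagents that add atoms: tert-butyldimethylsilyl chloride, CC(C)(C)[Si](C)(C)Cl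
Why: Standard silylation of a phenol, which masks the acidic OH for the halogen–metal exchange and later serves as the fluoride-labile trigger of the key step.

Step 4
Reactants: 6 (4-bromo-3,5-dimethylphenoxy)(tert-butyl)dimethylsilane; 4 (4S)-4-(prop-1-en-2-yl)tetrahydrofuran-2-ol
Product: 8 (3S)-1-[4-(tert-butyldimethylsilyloxy)-2,6-dimethylphenyl]-3-(prop-1-en-2-yl)butane-1,4-diol (both C1 epimers), via aryllithium 7 (not isolated)
Conditions: 6 (2.2 equiv), n-BuLi (2.2 equiv), THF, −78 °C; then 4 (1.0 equiv), −78 to 0 °C; H2O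
Reagents that add atoms: none
Why: Bromine–lithium exchange followed by 1,2-addition of the aryllithium to the open hydroxy-aldehyde form of the lactol (the first equivalent deprotonates it); the carbinol centre is deliberately formed without control because it is erased in step 10.

Step 5
Reactants: 8 (3S)-1-[4-(tert-butyldimethylsilyloxy)-2,6-dimethylphenyl]-3-(prop-1-en-2-yl)butane-1,4-diol
Product: 9 (2S)-4-[4-(tert-butyldimethylsilyloxy)-2,6-dimethylphenyl]-4-hydroxy-2-(prop-1-en-2-yl)butyl 4-methylbenzenesulfonate (both carbinol epimers)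
Conditions: TsCl (1.05 equiv), pyridine, CH2Cl2, 0 °C
Reagents that add atoms: 4-toluenesulfonyl chloride, Cc1ccc(cc1)S(=O)(=O)Cl
Why: Chemoselective sulfonylation, since the primary alcohol should react far faster than the benzylic alcohol that is shielded by two ortho methyl groups.

Step 6
Reactants: 9 (2S)-4-[4-(tert-butyldimethylsilyloxy)-2,6-dimethylphenyl]-4-hydroxy-2-(prop-1-en-2-yl)butyl 4-methylbenzenesulfonate
Product: 10 (2S)-4-(tert-butyldimethylsilyloxy)-4-[4-(tert-butyldimethylsilyloxy)-2,6-dimethylphenyl]-2-(prop-1-en-2-yl)butyl 4-methylbenzenesulfonate (both epimers at the silyloxy carbon)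
Conditions: TBSOTf, 2,6-lutidine, CH2Cl2, −78 to 0 °C
Reagents that add atoms: tert-butyldimethylsilyl trifluoromethanesulfonate, CC(C)(C)[Si](C)(C)OS(=O)(=O)C(F)(F)F
Why: Silyl triflate silylation of a hindered secondary alcohol, which blocks ring closure to a tetrahydrofuran and puts a bulky group on the later C1.

Step 7
Reactants: 10 (2S)-4-(tert-butyldimethylsilyloxy)-4-[4-(tert-butyldimethylsilyloxy)-2,6-dimethylphenyl]-2-(prop-1-en-2-yl)butyl 4-methylbenzenesulfonate
Product: 12 (3S)-1-(tert-butyldimethylsilyloxy)-6,10-dimethyl-3-(prop-1-en-2-yl)spiro[4.5]deca-6,9-dien-8-one (both C1 epimers), via cesium phenoxide 11 (not isolated)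
Conditions: CsF (3 equiv), DMF, 0.005 M, 60 °C
Reagents that add atoms: none
Why: Fluoride should remove only the aryl silyl ether, and the cesium phenoxide 11 then attacks the primary tosylate through its para carbon C5 in an SN2 displacement that breaks aromaticity and gives the cross-conjugated dienone. The closest known reaction type is the Winstein–Masamune alkylative dearomatisation of 4-(4-hydroxyphenyl)butyl sulfonates (Ar1-5 participation). Ring B is closed in the 5-exo-tet mode through the new C4–C5 bond. No new stereocentre arises, because C5 becomes quaternary but stays prostereogenic as long as its two ring A arms are identical, C3 is untouched and both C1 epimers should react alike. The step needs C- over O-alkylation, para over ortho attack and survival of the C1 silyl ether: the para tether rules out intramolecular O-alkylation and high dilution suppresses the intermolecular one, the methyl groups on C6 and C10 hold the side chain perpendicular to the ring above C5 and disfavour a planar quinone methide through allylic strain, and the hindered secondary silyl ether should resist fluoride. In one operation the quaternary spiro atom, ring B, the C8 carbonyl and both ring A double bonds are made from a flat phenol.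

Step 8
Reactants: 12 (3S)-1-(tert-butyldimethylsilyloxy)-6,10-dimethyl-3-(prop-1-en-2-yl)spiro[4.5]deca-6,9-dien-8-one
Product: 14 (3S,5R,10R)-1-(tert-butyldimethylsilyloxy)-6,10-dimethyl-3-(prop-1-en-2-yl)spiro[4.5]dec-6-en-8-one (both C1 epimers), via silyl dienol ether 13 (not isolated)
Conditions: Cu(OAc)2 (5 mol %), (S)-DTBM-SEGPHOS (5.5 mol %), (EtO)2MeSiH (1.5 equiv), toluene, 0 °C; then 1 M HCl, THF, 0 °C
Reagents that add atoms: none
Why: Asymmetric copper hydride conjugate reduction used as a desymmetrisation: the branched silyloxy-bearing C1 should shield one face of both enone arms so that hydride comes from the C4 side (methyl ends cis to C1); on that face the two β-carbons have opposite prochirality, so the ligand selects C10 and thereby fixes C5, and the silyl dienol ether 13 protects against a second reduction.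

Step 9
Reactants: 14 (3S,5R,10R)-1-(tert-butyldimethylsilyloxy)-6,10-dimethyl-3-(prop-1-en-2-yl)spiro[4.5]dec-6-en-8-one
Product: 15 (3S,5R,10R)-1-hydroxy-6,10-dimethyl-3-(prop-1-en-2-yl)spiro[4.5]dec-6-en-8-one (both C1 epimers)
Conditions: HF·pyridine, pyridine, THF, 0 °C to rt
Reagents that add atoms: none
Why: Acidic fluoride desilylation, chosen because it avoids a free alkoxide that could trigger a vinylogous retro-aldol opening of ring B.

Step 10
Reactants: 15 (3S,5R,10R)-1-hydroxy-6,10-dimethyl-3-(prop-1-en-2-yl)spiro[4.5]dec-6-en-8-one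
Product: 16 (3S,5R,10R)-6,10-dimethyl-3-(prop-1-en-2-yl)spiro[4.5]dec-6-ene-1,8-dione
Conditions: Dess–Martin periodinane, NaHCO3, CH2Cl2, 0 °C to rt
Reagents that add atoms: none
Why: Dess–Martin oxidation under buffered neutral conditions, which should merge both C1 epimers into one dione without touching the alkenes.

Step 11
Reactants: 16 (3S,5R,10R)-6,10-dimethyl-3-(prop-1-en-2-yl)spiro[4.5]dec-6-ene-1,8-dione
Product: 17 (1R,3S,5R,10R)-1-hydroxy-6,10-dimethyl-3-(prop-1-en-2-yl)spiro[4.5]dec-6-en-8-one
Conditions: LiAlH(Ot-Bu)3 (1.1 equiv), THF, −78 to −20 °C; aqueous NH4Cl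
Reagents that add atoms: none
Why: Chemo- and diastereoselective hydride reduction: the saturated cyclopentanone next to a quaternary carbon should react before the β,β-disubstituted enone (as in steroidal 17-keto-4-en-3-ones), and hydride should approach C1 from the side of the flat sp2 carbon C6 because the C10 methyl group covers the other face, which sets (1R).

Step 12
Reactants: 17 (1R,3S,5R,10R)-1-hydroxy-6,10-dimethyl-3-(prop-1-en-2-yl)spiro[4.5]dec-6-en-8-one
Product: 18 (1R,3S,5R,10R)-6,10-dimethyl-8-oxo-3-(prop-1-en-2-yl)spiro[4.5]dec-6-en-1-yl 2-methylpropanoate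
Conditions: (i-PrCO)2O, DMAP, Et3N, CH2Cl2, rt
Reagents that add atoms: 2-methylpropanoic anhydride, CC(C)C(=O)OC(=O)C(C)C
Why: DMAP-catalysed acylation of a hindered secondary alcohol with retention at C1 under conditions too weakly basic for retro-aldol cleavage.

Step 13
Reactants: 18 (1R,3S,5R,10R)-6,10-dimethyl-8-oxo-3-(prop-1-en-2-yl)spiro[4.5]dec-6-en-1-yl 2-methylpropanoate
Product: 19 (1R,3S,5R,9R,10S)-9-acetoxy-6,10-dimethyl-8-oxo-3-(prop-1-en-2-yl)spiro[4.5]dec-6-en-1-yl 2-methylpropanoate
Conditions: Mn(OAc)3 (4 equiv), benzene, reflux, Dean–Stark trap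
Reagents that add atoms: manganese triacetate, CC(=O)[O-].CC(=O)[O-].CC(=O)[O-].[Mn+3]
Why: α'-Acetoxylation of an enone by trivalent manganese acetate, in which acetate should enter at C9 trans to the neighbouring C10 methyl group to give the diequatorial and, at this epimerisable position, thermodynamically preferred (9R) isomer.

## Compound list

1 | furan-2(5H)-one | O=C1C=CCO1 | starting material
2 | 2-isopropenyl-4,4,5,5-tetramethyl-1,3,2-dioxaborolane | CC(=C)B1OC(C)(C)C(C)(C)O1 | starting material
3 | (S)-4-(prop-1-en-2-yl)dihydrofuran-2(3H)-one | C=C(C)[C@@H]1CC(=O)OC1 | intermediate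
4 | (4S)-4-(prop-1-en-2-yl)tetrahydrofuran-2-ol, both anomers | C=C(C)[C@@H]1CC(O)OC1 | intermediate
5 | 4-bromo-3,5-dimethylphenol | Cc1cc(O)cc(C)c1Br | starting material
6 | (4-bromo-3,5-dimethylphenoxy)(tert-butyl)dimethylsilane | Cc1cc(O[Si](C)(C)C(C)(C)C)cc(C)c1Br | intermediate
7 | [4-(tert-butyldimethylsilyloxy)-2,6-dimethylphenyl]lithium, not isolated | [Li]c1c(C)cc(O[Si](C)(C)C(C)(C)C)cc1C | intermediate
8 | (3S)-1-[4-(tert-butyldimethylsilyloxy)-2,6-dimethylphenyl]-3-(prop-1-en-2-yl)butane-1,4-diol, both C1 epimers | C=C(C)[C@@H](CO)CC(O)c1c(C)cc(O[Si](C)(C)C(C)(C)C)cc1C | intermediate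
9 | (2S)-4-[4-(tert-butyldimethylsilyloxy)-2,6-dimethylphenyl]-4-hydroxy-2-(prop-1-en-2-yl)butyl 4-methylbenzenesulfonate, both carbinol epimers | C=C(C)[C@@H](COS(=O)(=O)c1ccc(C)cc1)CC(O)c1c(C)cc(O[Si](C)(C)C(C)(C)C)cc1C | intermediate
10 | (2S)-4-(tert-butyldimethylsilyloxy)-4-[4-(tert-butyldimethylsilyloxy)-2,6-dimethylphenyl]-2-(prop-1-en-2-yl)butyl 4-methylbenzenesulfonate, both epimers at the silyloxy carbon | C=C(C)[C@@H](COS(=O)(=O)c1ccc(C)cc1)CC(O[Si](C)(C)C(C)(C)C)c1c(C)cc(O[Si](C)(C)C(C)(C)C)cc1C | intermediate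
11 | cesium phenoxide of 10, not isolated | [Cs+].C=C(C)[C@@H](COS(=O)(=O)c1ccc(C)cc1)CC(O[Si](C)(C)C(C)(C)C)c1c(C)cc([O-])cc1C | intermediate
12 | (3S)-1-(tert-butyldimethylsilyloxy)-6,10-dimethyl-3-(prop-1-en-2-yl)spiro[4.5]deca-6,9-dien-8-one, both C1 epimers | C=C(C)[C@@H]1CC(O[Si](C)(C)C(C)(C)C)C2(C1)C(C)=CC(=O)C=C2C | intermediate
13 | (3S,5R,10R)-1-(tert-butyldimethylsilyloxy)-8-[diethoxy(methyl)silyloxy]-6,10-dimethyl-3-(prop-1-en-2-yl)spiro[4.5]deca-6,8-diene, not isolated | C=C(C)[C@@H]1CC(O[Si](C)(C)C(C)(C)C)[C@@]2(C1)C(C)=CC(O[Si](C)(OCC)OCC)=C[C@H]2C | intermediate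
14 | (3S,5R,10R)-1-(tert-butyldimethylsilyloxy)-6,10-dimethyl-3-(prop-1-en-2-yl)spiro[4.5]dec-6-en-8-one, both C1 epimers | C=C(C)[C@@H]1CC(O[Si](C)(C)C(C)(C)C)[C@@]2(C1)C(C)=CC(=O)C[C@H]2C | intermediate
15 | (3S,5R,10R)-1-hydroxy-6,10-dimethyl-3-(prop-1-en-2-yl)spiro[4.5]dec-6-en-8-one, both C1 epimers | C=C(C)[C@@H]1CC(O)[C@@]2(C1)C(C)=CC(=O)C[C@H]2C | intermediate
16 | (3S,5R,10R)-6,10-dimethyl-3-(prop-1-en-2-yl)spiro[4.5]dec-6-ene-1,8-dione | C=C(C)[C@@H]1CC(=O)[C@@]2(C1)C(C)=CC(=O)C[C@H]2C | intermediate
17 | (1R,3S,5R,10R)-1-hydroxy-6,10-dimethyl-3-(prop-1-en-2-yl)spiro[4.5]dec-6-en-8-one | C=C(C)[C@@H]1C[C@@H](O)[C@@]2(C1)C(C)=CC(=O)C[C@H]2C | intermediate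
18 | (1R,3S,5R,10R)-6,10-dimethyl-8-oxo-3-(prop-1-en-2-yl)spiro[4.5]dec-6-en-1-yl 2-methylpropanoate | C=C(C)[C@@H]1C[C@@H](OC(=O)C(C)C)[C@@]2(C1)C(C)=CC(=O)C[C@H]2C | intermediate
19 | (1R,3S,5R,9R,10S)-9-acetoxy-6,10-dimethyl-8-oxo-3-(prop-1-en-2-yl)spiro[4.5]dec-6-en-1-yl 2-methylpropanoate | C=C(C)[C@@H]1C[C@@H](OC(=O)C(C)C)[C@@]2(C1)C(C)=CC(=O)[C@H](OC(C)=O)[C@H]2C | target

## Step count and weak points

Total step count: 13. Longest linear sequence: 12 (steps 1, 2 and 4 to 13, counted from compound 1).

**Step 8.**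
- What may go wrong: hydride transfer next to the quaternary carbon may be sluggish. Discrimination between the two enone arms or between their faces may be poor, and over-reduction may set in.
- Fallback: it sets out from 12 and comes back at 14. Both arms are reduced exhaustively from the less hindered C4 side with catalytic [(Ph3P)CuH]6, PhSiH3 and t-BuOH in toluene. This gives the saturated ketone (3S,6S,10R)-1-(tert-butyldimethylsilyloxy)-6,10-dimethyl-3-(prop-1-en-2-yl)spiro[4.5]decan-8-one F1.
- The two α-methylene groups of F1 are then told apart by a chiral lithium amide deprotonation, using lithium (R,R)-bis(1-phenylethyl)amide with TMSCl as internal quench in THF at −100 °C (the antipode if needed). This reaction is known for cis-3,5-dimethylcyclohexanones. It gives the silyl enol ether 8-trimethylsilyloxy-spiro[4.5]dec-7-ene F2.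
- A Saegusa–Ito oxidation with Pd(OAc)2 in MeCN then installs the C6–C7 double bond. This erases the auxiliary C6 stereocentre and delivers 14.

**Step 7.**
- What may go wrong: intermolecular O-alkylation to oligomers may compete. Displacement at the β-branched C4 may be slow. Loss of the C1 silyl ether would be followed by closure to a tetrahydrofuran.
- Fallback: it sets out from 8 and comes back at 12. Diol 8 is persilylated with TBSOTf and 2,6-lutidine to the tris(silyl) ether F3.
- The primary alkyl and the aryl silyl ethers are cleaved with acetic-acid-buffered Bu4NF at 0 °C. The hindered secondary ether should remain, giving the phenol alcohol 4-[1-(tert-butyldimethylsilyloxy)-4-hydroxy-3-(prop-1-en-2-yl)butyl]-3,5-dimethylphenol F4.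
- Ring B is then closed by a Mitsunobu reaction (1,1'-(azodicarbonyl)dipiperidine, PBu3, benzene, high dilution). The alcohol is activated as an alkoxyphosphonium ion paired with the phenoxide, so that neither a preformed sulfonate nor fluoride is present.

**Step 13.**
- What may go wrong: radical addition at the isopropenyl group may occur at reflux. Conversion may be incomplete, and a mixture of C9 epimers may form.
- Fallback: it sets out from 18 and comes back at 19. Kinetic deprotonation at C9 with LiN(SiMe3)2 and TMSCl in THF at −78 °C gives the cross-conjugated trimethylsilyl dienol ether F5.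
- A Rubottom-type acetoxylation with Pb(OAc)4 in CH2Cl2 at −20 °C then places the acetate at C9.
- Any axial epimer should drift to the equatorial (9R) isomer on brief exposure to a mild amine base.

Further compounds
F1 | step 8 | (3S,6S,10R)-1-(tert-butyldimethylsilyloxy)-6,10-dimethyl-3-(prop-1-en-2-yl)spiro[4.5]decan-8-one, both ring A methyl groups cis to C1, both C1 epimers | C=C(C)[C@@H]1CC(O[Si](C)(C)C(C)(C)C)[C@@]2(C1)[C@@H](C)CC(=O)C[C@H]2C
F2 | step 8 | (3S,6S,10R)-1-(tert-butyldimethylsilyloxy)-6,10-dimethyl-3-(prop-1-en-2-yl)-8-(trimethylsilyloxy)spiro[4.5]dec-7-ene, both C1 epimers | C=C(C)[C@@H]1CC(O[Si](C)(C)C(C)(C)C)[C@@]2(C1)[C@@H](C)C=C(O[Si](C)(C)C)C[C@H]2C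
F3 | step 7 | (3S)-1,4-bis(tert-butyldimethylsilyloxy)-1-[4-(tert-butyldimethylsilyloxy)-2,6-dimethylphenyl]-3-(prop-1-en-2-yl)butane, both C1 epimers | C=C(C)[C@@H](CO[Si](C)(C)C(C)(C)C)CC(O[Si](C)(C)C(C)(C)C)c1c(C)cc(O[Si](C)(C)C(C)(C)C)cc1C
F4 | step 7 | 4-[(3S)-1-(tert-butyldimethylsilyloxy)-4-hydroxy-3-(prop-1-en-2-yl)butyl]-3,5-dimethylphenol, both epimers at the silyloxy carbon | C=C(C)[C@@H](CO)CC(O[Si](C)(C)C(C)(C)C)c1c(C)cc(O)cc1C
F5 | step 13 | (1R,3S,5R,10R)-6,10-dimethyl-3-(prop-1-en-2-yl)-8-(trimethylsilyloxy)spiro[4.5]deca-6,8-dien-1-yl 2-methylpropanoate | C=C(C)[C@@H]1C[C@@H](OC(=O)C(C)C)[C@@]2(C1)C(C)=CC(O[Si](C)(C)C)=C[C@H]2C
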